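**Assumptions.** 1,4-Dioxaspiro[4.5]dec-6-en-8-one, 3-bromofuran, 2,3-dibromopropene, propyne and tert-butyl acetate are taken as cheap catalogue compounds. Late compounds carry briarane locants: ring carbons C1–C10 and C1/C10–C14, CH3-15 on C1, CH3-16 on C5, lactone C17–C18(=O) with CH3-19 on C17, C20 on C11.

## Retrosynthetic overview

1. Target ⇐ triacetylation of a tetraol, whose 18,7-lactone ⇐ a 7,8-epoxy-18,9-lactone (silanolate opening, then carboxylate attack at C7 with inversion); both epoxides ⇐ one peracid treatment of a triene diol.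
2. 2,14-Diol ⇐ 2,14-diketone (bulky hydride at C14, then hydroxyl-directed hydride at C2).
3. Key disconnection: diketo lactone ⇐ a trans-1,2-dialkenylcyclohex-3-enol by anionic oxy-Cope ring expansion (C9–C10, ten-membered ring), followed in the same flask by Claisen acylation of the released enolate by a tethered tert-butyl ester (C1–C14, six-membered ring, quaternary C1).
4. Carbinol ⇐ (R)-2-(3-furyl)-4-methylcyclohex-3-enone + a dienyllithium; the furan is the masked C8/C9/C17/C18 unit (singlet oxygen, then MeCu/Et3SiCl); the ketone ⇐ Rh/BINAP 1,4-addition to a ketal enone (the only external source of chirality).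
5. Ring order: sacrificial cyclohexene → ten- and six-membered carbocycles together (plus a provisional 18,9-lactone) → two epoxides → final 18,7-lactone.

## Route

Step 1
Reactants: 1 tert-butyl acetate; 2 2,3-dibromoprop-1-ene
Product: 4 tert-butyl 4-bromopent-4-enoate, via lithium enolate 3 (not isolated)
Conditions: LDA, THF, −78 °C; then 2, DMPU, −78 → −20 °C
Reagents that add atoms: none
Why: SN2 alkylation of a lithium ester enolate at the allylic bromide, the vinylic bromide being inert; no stereocentre.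

Step 2
Reactants: 4 tert-butyl 4-bromopent-4-enoate; 5 propyne
Product: 6 tert-butyl 4-methylidenehept-5-ynoate
Conditions: PdCl2(PPh3)2 (3 mol%), CuI (6 mol%), iPr2NH, THF, 23 °C
Reagents that add atoms: none
Why: Sonogashira coupling of a 2-bromo-1-alkene with a terminal alkyne; no stereocentre.

Step 3
Reactants: 6 tert-butyl 4-methylidenehept-5-ynoate
Product: 8 tert-butyl (5E)-6-iodo-4-methylidenehept-5-enoate, via alkenylzirconocene 7 (not isolated)
Conditions: Cp2Zr(H)Cl (1.3 equiv), THF, 23 °C, dark; then I2, 0 °C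
Reagents that add atoms: iodine, II
Why: syn-Hydrozirconation (Schwartz) puts Zr on the less hindered methyl-bearing alkyne carbon and iododezirconation with retention gives the iodide with I trans to C4, the geometry the later chair transition state needs.

Step 4
Reactants: 9 3-bromofuran; 10 1,4-dioxaspiro[4.5]dec-6-en-8-one
Product: 13 trimethyl{[(6R)-6-(furan-3-yl)-1,4-dioxaspiro[4.5]dec-7-en-8-yl]oxy}silane, via 3-furyllithium 11 (not isolated), via 3-furylzinc chloride 12 (not isolated)
Conditions: 9, n-BuLi, THF, −78 °C; ZnCl2, −78 → 0 °C; then 10, [RhCl((R)-binap)]2 (3 mol% Rh), Me3SiCl, THF, 20 °C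
Reagents that add atoms: chlorotrimethylsilane, C[Si](C)(C)Cl
Why: Rh/BINAP-catalysed asymmetric 1,4-addition of an arylzinc chloride (Hayashi type) with in situ silylation; (R)-BINAP, the enantiomer that gives (R)-3-arylcyclohexanones, sets the (6R) centre and the enolate is trapped regiospecifically.

Step 5
Reactants: 13 trimethyl{[(6R)-6-(furan-3-yl)-1,4-dioxaspiro[4.5]dec-7-en-8-yl]oxy}silane
Product: 14 (6R)-6-(furan-3-yl)-1,4-dioxaspiro[4.5]dec-7-en-8-yl trifluoromethanesulfonate
Conditions: PhNTf2, CsF, DME, 23 °C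
Reagents that add atoms: N-phenylbis(trifluoromethanesulfonimide), O=S(=O)(N(c1ccccc1)S(=O)(=O)C(F)(F)F)C(F)(F)F
Why: Fluoride-induced desilylation frees the regiodefined enolate, which is O-triflated (enol triflate formation); the stereocentre is not touched.

Step 6
Reactants: 14 (6R)-6-(furan-3-yl)-1,4-dioxaspiro[4.5]dec-7-en-8-yl trifluoromethanesulfonate
Product: 15 (6R)-6-(furan-3-yl)-8-methyl-1,4-dioxaspiro[4.5]dec-7-ene
Conditions: MeMgBr (1.5 equiv), Fe(acac)3 (5 mol%), THF/NMP, −20 → 0 °C
Reagents that add atoms: methylmagnesium bromide, C[Mg]Br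
Why: Iron-catalysed Kumada-type cross-coupling of an alkenyl triflate installs the future CH3-16 on the future (Z)-C5=C6 bond; the stereocentre is not affected.

Step 7
Reactants: 15 (6R)-6-(furan-3-yl)-8-methyl-1,4-dioxaspiro[4.5]dec-7-ene
Product: 16 (2R)-2-(furan-3-yl)-4-methylcyclohex-3-en-1-one
Conditions: I2 (10 mol%), acetone/H2O (20:1), 23 °C, 15 min; used at once
Reagents that add atoms: water, O
Why: Iodine-catalysed near-neutral deketalisation, chosen so that the doubly activated α-stereocentre and the β,γ-alkene survive until the ketone is consumed.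

Step 8
Reactants: 8 tert-butyl (5E)-6-iodo-4-methylidenehept-5-enoate; 16 (2R)-2-(furan-3-yl)-4-methylcyclohex-3-en-1-one
Product: 18 tert-butyl (5E)-6-[(1R,2R)-2-(furan-3-yl)-1-hydroxy-4-methylcyclohex-3-en-1-yl]-4-methylidenehept-5-enoate, via dienyllithium 17 (not isolated)
Conditions: 8, t-BuLi (2.05 equiv), Et2O, −100 °C; LaCl3·2LiCl (1 equiv), then 16, THF, −78 °C; aq NH4Cl
Reagents that add atoms: none
Why: Iodine–lithium exchange with retention (the ester sits trans to Li and cannot cyclise), then lanthanum-promoted 1,2-addition with little enolisation; equatorial attack anti to the furyl group gives the trans-dialkenyl carbinol (new centre 1R).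

Step 9
Reactants: 18 tert-butyl (5E)-6-[(1R,2R)-2-(furan-3-yl)-1-hydroxy-4-methylcyclohex-3-en-1-yl]-4-methylidenehept-5-enoate
Product: 19 tert-butyl (5E)-6-[(1R,2R)-1-hydroxy-2-(2-hydroxy-5-oxo-2,5-dihydrofuran-3-yl)-4-methylcyclohex-3-en-1-yl]-4-methylidenehept-5-enoate (lactol epimers)
Conditions: O2, hν, tetraphenylporphyrin (cat.), iPr2NEt, CH2Cl2, −78 °C
Reagents that add atoms: oxygen, O=O
Why: Singlet-oxygen [4+2] addition to the furan and base-induced fragmentation of the endoperoxide at the unhindered α-CH (regioselective 3-alkylfuran photooxygenation) place the lactol carbon next to the substituted carbon; the furan reacts far faster than the trisubstituted alkenes and existing centres are untouched.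

Step 10
Reactants: 19 tert-butyl (5E)-6-[(1R,2R)-1-hydroxy-2-(2-hydroxy-5-oxo-2,5-dihydrofuran-3-yl)-4-methylcyclohex-3-en-1-yl]-4-methylidenehept-5-enoate
Product: 20 (3E)-3-[(1R,6R)-6-[(2E)-7-tert-butoxy-4-methylidene-7-oxohept-2-en-2-yl]-6-hydroxy-3-methylcyclohex-2-en-1-yl]-2-methyl-4-[(triethylsilyl)oxy]but-3-enoic acid (C2 epimers; kept as its Et3NH+ salt)
Conditions: Me2CuLi (3.5 equiv, from MeLi/CuI), Et3SiCl (3 equiv), THF, −78 °C; pH 7 buffer
Reagents that add atoms: lithium dimethylcuprate, [Li+].C[Cu-]C; chlorotriethylsilane, CC[Si](Cl)(CC)CC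
Why: Proposed new method: the deprotonated lactol opens to the (Z)-4-oxo-2-enoate, whose s-trans enal (s-cis is disfavoured by carboxylate/carbonyl repulsion) takes methyl at the carbon β to the aldehyde (the closed butenolide is blocked at its fully substituted β-carbon), and Et3SiCl traps the enolate with O–Si cis to the ring carbon while the hindered tertiary alkoxide stays free; closest known reaction is the chlorosilane-accelerated Gilman conjugate addition to enals, with C17 left unset here and fixed in step 14.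

Step 11
Reactants: 20 (3E)-3-[(1R,6R)-6-[(2E)-7-tert-butoxy-4-methylidene-7-oxohept-2-en-2-yl]-6-hydroxy-3-methylcyclohex-2-en-1-yl]-2-methyl-4-[(triethylsilyl)oxy]but-3-enoic acid
Product: 23 2,14-dioxobriara-5Z,7E,11(20)-trien-18,9-olide (C1/C9/C10 as in 30; C17 epimers), via oxy-Cope enolate 21 (not isolated), via silyl ether diketo acid 22 (not isolated)
Conditions: KHMDS (4 equiv), 18-crown-6 (4 equiv), THF, −40 → 0 °C; then 1 M HCl, THF, 23 °C
Reagents that add atoms: none
Why: Proposed new method: the potassium alkoxide undergoes a chair [3,3] shift (both alkenyl groups equatorial, C11 pseudo-equatorial on C10 and O–Si pseudo-axial on C9), which opens the cyclohexene to the ten-membered ring, keeps C5=C6 Z, makes C7=C8 E and transfers the carbinol chirality to C9 and C10 as in 30; the released (E)-enolate is then acylated 6-exo by the tethered tert-butyl ester from its open peripheral face (Claisen/Dieckmann), closing the six-membered ring with CH3-15 trans to H-10, excess base enolising the product to pull the equilibrium over, and the acid work-up removes the silyl group and closes the 18,9-lactone; closest known reactions are the anionic oxy-Cope ring expansion of 1,2-divinylcyclohexanols with in situ enolate capture and the Dieckmann synthesis of 2,2-disubstituted 1,3-diketones.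

Step 12
Reactants: 23 2,14-dioxobriara-5Z,7E,11(20)-trien-18,9-olide
Product: 25 2,14-dihydroxybriara-5Z,7E,11(20)-trien-18,9-olide (C1/C2/C9/C10/C14 as in 30; C17 epimers), via 14-hydroxy ketone 24 (not isolated)
Conditions: L-Selectride (1.1 equiv), THF, −78 °C; then AcOH, MeCN, Me4NBH(OAc)3 (5 equiv), −25 °C
Reagents that add atoms: none
Why: The bulky hydride attacks the more reactive cyclohexanone equatorially to give the axial 14-OH (trans to CH3-15), and this hydroxyl then delivers hydride to the medium-ring C2 ketone through a six-membered triacetoxyborohydride transition state (Evans–Saksena reduction) to give the 1,3-anti diol found in 30.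

Step 13
Reactants: 25 2,14-dihydroxybriara-5Z,7E,11(20)-trien-18,9-olide
Product: 26 7,8:11,20-diepoxy-2,14-dihydroxybriar-5Z-en-18,9-olide (C8 and C11 as in 30; C7 still to be inverted; C17 epimers)
Conditions: mCPBA (2.3 equiv), NaHCO3, CH2Cl2, −20 → 0 °C
Reagents that add atoms: 3-chloroperbenzoic acid, O=C(OO)c1cccc(Cl)c1
Why: Prilezhaev epoxidation: the strained (E)-C7=C8 bond, held by the 18,9-lactone so that C10 and the ring chain cover one face, is attacked on the open face anti to C10 (correct C8), and the exocyclic C11=C20 is attacked from the equatorial side away from axial CH3-15 (O equatorial, 11R), while C5=C6 is deactivated by the new allylic epoxide.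

Step 14
Reactants: 26 7,8:11,20-diepoxy-2,14-dihydroxybriar-5Z-en-18,9-olide
Product: 29 2,8,9,14-tetrahydroxy-11,20-epoxybriar-5Z-en-18,7-olide (all stereocentres as in 30), via ring-opened carboxylate 27 (not isolated), via C17-epimeric tetraol 28 (not isolated)
Conditions: KOSiMe3 (1.2 equiv), THF, 0 °C; NaH2PO4 buffer (pH 5), 35 °C; then DBU (0.3 equiv), toluene, 60 °C
Reagents that add atoms: potassium trimethylsilanolate, C[Si](C)(C)[O-].[K+]
Why: Silanolate cleavage of the lactone gives the carboxylate with O9 capped as its silyl ether (no free alkoxide for Payne or oxolane side reactions), the carboxylate opens the allylic epoxide at C7 with inversion (SN2, 5-ring) to set C7 and free the 8-OH, and base equilibration of the lactone α-carbon puts CH3-19 trans to the bulky C9 substituent (17R).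

Step 15
Reactants: 29 2,8,9,14-tetrahydroxy-11,20-epoxybriar-5Z-en-18,7-olide
Product: 30 junceellolide K
Conditions: Ac2O (6 equiv), DMAP (0.2 equiv), pyridine, CH2Cl2, 0 → 23 °C
Reagents that add atoms: acetic anhydride, CC(=O)OC(C)=O
Why: DMAP-catalysed acetylation of the three secondary alcohols, the hindered tertiary 8-OH staying free; no stereocentre is touched.

## Compound list

1 | tert-butyl acetate | CC(=O)OC(C)(C)C | starting material
2 | 2,3-dibromoprop-1-ene | C=C(Br)CBr | starting material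
3 | lithium enolate of tert-butyl acetate (not isolated) | [Li]OC(=C)OC(C)(C)C | intermediate
4 | tert-butyl 4-bromopent-4-enoate | C=C(Br)CCC(=O)OC(C)(C)C | intermediate
5 | propyne | CC#C | starting material
6 | tert-butyl 4-methylidenehept-5-ynoate | CC#CC(=C)CCC(=O)OC(C)(C)C | intermediate
7 | chlorobis(cyclopentadienyl)[(E)-alkenyl]zirconium from 6, Zr trans to C4 (not isolated) | C/C(=C\C(=C)CCC(=O)OC(C)(C)C)[Zr](Cl)(C1C=CC=C1)C1C=CC=C1 | intermediate
8 | tert-butyl (5E)-6-iodo-4-methylidenehept-5-enoate | I/C(C)=C/C(=C)CCC(=O)OC(C)(C)C | intermediate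
9 | 3-bromofuran | Brc1ccoc1 | starting material
10 | 1,4-dioxaspiro[4.5]dec-6-en-8-one | O=C1C=CC2(CC1)OCCO2 | starting material
11 | 3-furyllithium (not isolated) | [Li]c1ccoc1 | intermediate
12 | 3-furylzinc chloride (not isolated) | Cl[Zn]c1ccoc1 | intermediate
13 | trimethyl{[(6R)-6-(furan-3-yl)-1,4-dioxaspiro[4.5]dec-7-en-8-yl]oxy}silane | C[Si](C)(C)OC1=C[C@H](c2ccoc2)C2(CC1)OCCO2 | intermediate
14 | (6R)-6-(furan-3-yl)-1,4-dioxaspiro[4.5]dec-7-en-8-yl trifluoromethanesulfonate | O=S(=O)(OC1=C[C@H](c2ccoc2)C2(CC1)OCCO2)C(F)(F)F | intermediate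
15 | (6R)-6-(furan-3-yl)-8-methyl-1,4-dioxaspiro[4.5]dec-7-ene | CC1=C[C@H](c2ccoc2)C2(CC1)OCCO2 | intermediate
16 | (2R)-2-(furan-3-yl)-4-methylcyclohex-3-en-1-one | CC1=C[C@H](c2ccoc2)C(=O)CC1 | intermediate
17 | tert-butyl 6-lithio-4-methylidenehept-5-enoate, Li trans to C4 as in 8 (not isolated) | [Li]/C(C)=C/C(=C)CCC(=O)OC(C)(C)C | intermediate
18 | tert-butyl (5E)-6-[(1R,2R)-2-(furan-3-yl)-1-hydroxy-4-methylcyclohex-3-en-1-yl]-4-methylidenehept-5-enoate | O[C@]1(/C(C)=C/C(=C)CCC(=O)OC(C)(C)C)CCC(C)=C[C@@H]1c1ccoc1 | intermediate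
19 | tert-butyl (5E)-6-[(1R,2R)-1-hydroxy-2-(2-hydroxy-5-oxo-2,5-dihydrofuran-3-yl)-4-methylcyclohex-3-en-1-yl]-4-methylidenehept-5-enoate (lactol epimers) | O[C@]1(/C(C)=C/C(=C)CCC(=O)OC(C)(C)C)CCC(C)=C[C@@H]1C1=CC(=O)OC1O | intermediate
20 | (3E)-3-[(1R,6R)-6-[(2E)-7-tert-butoxy-4-methylidene-7-oxohept-2-en-2-yl]-6-hydroxy-3-methylcyclohex-2-en-1-yl]-2-methyl-4-[(triethylsilyl)oxy]but-3-enoic acid (C2 epimers; O–Si cis to the ring carbon) | O[C@]1(/C(C)=C/C(=C)CCC(=O)OC(C)(C)C)CCC(C)=C[C@@H]1/C(=C\O[Si](CC)(CC)CC)C(C)C(=O)O | intermediate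
21 | dipotassium 14-tert-butoxy-14-oxo-2-oxido-9-(triethylsilyloxy)-1,14-secobriara-1(2)Z,5Z,7E,11(20)-tetraen-18-oate, C9/C10 as in 30 (not isolated) | [K+].[K+].[O-]/C1CC/C(C)=C\C=C(/C(C)C(=O)[O-])[C@@H](O[Si](CC)(CC)CC)[C@@H](C(=C)CCC(=O)OC(C)(C)C)/C(C)=1 | intermediate
22 | 2,14-dioxo-9-(triethylsilyloxy)briara-5Z,7E,11(20)-trien-18-oic acid, C1/C9/C10 as in 30 (not isolated) | O=C1CC/C(C)=C\C=C(/C(C)C(=O)O)[C@@H](O[Si](CC)(CC)CC)[C@H]2C(=C)CCC(=O)[C@]12C | intermediate
23 | 2,14-dioxobriara-5Z,7E,11(20)-trien-18,9-olide (C1/C9/C10 as in 30; C17 epimers) | O=C1CC/C(C)=C\C=C2/C(C)C(=O)O[C@H]2[C@H]2C(=C)CCC(=O)[C@]12C | intermediate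
24 | 14-hydroxy-2-oxobriara-5Z,7E,11(20)-trien-18,9-olide, 14-OH axial as in 30 (not isolated) | O=C1CC/C(C)=C\C=C2/C(C)C(=O)O[C@H]2[C@H]2C(=C)CC[C@H](O)[C@]12C | intermediate
25 | 2,14-dihydroxybriara-5Z,7E,11(20)-trien-18,9-olide (C1/C2/C9/C10/C14 as in 30; C17 epimers) | O[C@H]1CC/C(C)=C\C=C2/C(C)C(=O)O[C@H]2[C@H]2C(=C)CC[C@H](O)[C@]12C | intermediate
26 | 7,8:11,20-diepoxy-2,14-dihydroxybriar-5Z-en-18,9-olide (C7 opposite to 30, all other set centres as in 30; C17 epimers) | O[C@H]1CC/C(C)=C\[C@H]2O[C@@]23C(C)C(=O)O[C@H]3[C@H]2[C@]3(CC[C@H](O)[C@]12C)CO3 | intermediate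
27 | potassium 7,8:11,20-diepoxy-2,14-dihydroxy-9-(trimethylsilyloxy)briar-5Z-en-18-oate (not isolated) | [K+].O[C@H]1CC/C(C)=C\[C@H]2O[C@]2(C(C)C(=O)[O-])[C@@H](O[Si](C)(C)C)[C@H]2[C@]3(CC[C@H](O)[C@]12C)CO3 | intermediate
28 | 2,8,9,14-tetrahydroxy-11,20-epoxybriar-5Z-en-18,7-olide, C17 epimers (not isolated) | O[C@H]1CC/C(C)=C\[C@@H]2OC(=O)C(C)[C@@]2(O)[C@@H](O)[C@H]2[C@]3(CC[C@H](O)[C@]12C)CO3 | intermediate
29 | 2,8,9,14-tetrahydroxy-11,20-epoxybriar-5Z-en-18,7-olide (tri-O-deacetyl 30, all centres as in 30) | O[C@H]1CC/C(C)=C\[C@@H]2OC(=O)[C@H](C)[C@@]2(O)[C@@H](O)[C@H]2[C@]3(CC[C@H](O)[C@]12C)CO3 | intermediate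
30 | junceellolide K, (1S,2S,5Z,7S,8S,9S,10S,11R,14S,17R)-2,9,14-triacetoxy-8-hydroxy-11,20-epoxybriar-5-en-18,7-olide | CC(=O)O[C@H]1CC/C(C)=C\[C@@H]2OC(=O)[C@H](C)[C@@]2(O)[C@@H](OC(C)=O)[C@H]2[C@]3(CC[C@H](OC(C)=O)[C@]12C)CO3 | target

## Step count and risk

Total steps: 15. Longest linear sequence: 12 (steps 4–15 from 9 and 10); the three-step branch (steps 1–3) joins at step 8.

The three steps most likely to fail:

Step 11 (oxy-Cope/Claisen cascade). The Claisen closure may not follow the sigmatropic shift, or the silyl group may migrate to the alkoxide. The fallback sets out from 20 and separates the two ring formations. KHMDS (2.2 equiv)/18-crown-6 at −40 °C with an NH4Cl quench stops after the oxy-Cope shift and gives the ten-membered keto ester F1. TFA in CH2Cl2 removes the tert-butyl ester and the silyl ether and closes the 18,9-lactone to keto acid F2. EDC/C6F5OH gives the pentafluorophenyl ester F3. MgBr2·OEt2/iPr2NEt (soft enolisation toward the more substituted C1 and charge-neutral C-acylation, so no alkoxide is present to reverse it) then closes the six-membered ring. The route is rejoined at 23.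

Step 12 (C2 reduction). The directed hydride delivery across the quaternary C1 may be slow or give the 2-epimer. The fallback sets out from 24, isolated after the L-Selectride stage. An Evans–Tishchenko reduction (SmI2 15 mol%, CH3CHO, THF, −10 °C) transfers hydride within a samarium-bound hemiacetal and gives the anti 2-hydroxy 14-acetate F4. The conditions of step 13 convert it to the diepoxide acetate F5. Step 14 run with 2.5 equiv KOSiMe3 also cleaves the acetate, and the route is rejoined at 29.

Step 13 (double epoxidation). C5=C6 may compete, or the peracid may take the wrong face of C7=C8. The fallback sets out from 25 and lets the carboxylate choose the alkene. KOSiMe3 opens the lactone to the carboxylate F6. Kinetic iodolactonisation (I2, NaHCO3, MeCN, 0 °C; 4-exo, iodonium on the open face, carboxylate from the inner face) gives the iodo β-lactone F7 with the C8–O bond as in 30. AgOTf in aqueous acetone solvolyses the allylic iodide from the open face at C7, and the new 7-OH opens the strained β-lactone to the 18,7-lactone triol F8, which also loses the silyl group. mCPBA (1.1 equiv) then epoxidises the remaining exocyclic alkene, and the route is rejoined at 28.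

Further compounds

F1 | step 11 | 14-tert-butoxy-2,14-dioxo-9-(triethylsilyloxy)-1,14-secobriara-5Z,7E,11(20)-trien-18-oic acid (C1 and C17 epimers) | O=C1CC/C(C)=C\C=C(/C(C)C(=O)O)[C@@H](O[Si](CC)(CC)CC)[C@@H](C(=C)CCC(=O)OC(C)(C)C)C1C
F2 | step 11 | 2-oxo-1,14-secobriara-5Z,7E,11(20)-trien-18,9-olid-14-oic acid (C1 and C17 epimers) | O=C1CC/C(C)=C\C=C2/C(C)C(=O)O[C@H]2[C@@H](C(=C)CCC(=O)O)C1C
F3 | step 11 | pentafluorophenyl ester of F2 | O=C1CC/C(C)=C\C=C2/C(C)C(=O)O[C@H]2[C@@H](C(=C)CCC(=O)Oc2c(F)c(F)c(F)c(F)c2F)C1C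
F4 | step 12 | 14-acetoxy-2-hydroxybriara-5Z,7E,11(20)-trien-18,9-olide (C17 epimers) | O[C@H]1CC/C(C)=C\C=C2/C(C)C(=O)O[C@H]2[C@H]2C(=C)CC[C@H](OC(C)=O)[C@]12C
F5 | step 12 | 14-acetoxy-7,8:11,20-diepoxy-2-hydroxybriar-5Z-en-18,9-olide (C17 epimers) | O[C@H]1CC/C(C)=C\[C@H]2O[C@@]23C(C)C(=O)O[C@H]3[C@H]2[C@]3(CC[C@H](OC(C)=O)[C@]12C)CO3
F6 | step 13 | potassium 2,14-dihydroxy-9-(trimethylsilyloxy)briara-5Z,7E,11(20)-trien-18-oate (C17 epimers) | [K+].O[C@H]1CC/C(C)=C\C=C(/C(C)C(=O)[O-])[C@@H](O[Si](C)(C)C)[C@H]2C(=C)CC[C@H](O)[C@]12C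
F7 | step 13 | 2,14-dihydroxy-7-iodo-9-(trimethylsilyloxy)briara-5Z,11(20)-dien-18,8-olide (β-lactone; C17 epimers) | O[C@H]1CC/C(C)=C\[C@H](I)[C@]2(OC(=O)C2C)[C@@H](O[Si](C)(C)C)[C@H]2C(=C)CC[C@H](O)[C@]12C
F8 | step 13 | 2,8,9,14-tetrahydroxybriara-5Z,11(20)-dien-18,7-olide (C17 epimers) | O[C@H]1CC/C(C)=C\[C@@H]2OC(=O)C(C)[C@@]2(O)[C@@H](O)[C@H]2C(=C)CC[C@H](O)[C@]12C
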